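At early times I read the earlier runs as molar target, not percent, and they coincide: at 12.0 min the north-west run holds 0.0654 M, the south-east run 0.0648 M and the south-west run 0.0666 M. Up to this reading, target in these runs grows at zero order in the charge.

| setting | north-west | south-east | south-west | Sunday's | Monday's |
|---|---|---|---|---|---|
| solid substrate | 0.60 M | 1.2 M | 1.8 M | 2.0 M | 0.60 M |
| gas phase | 200 mM (held) | 200 mM (held) | 200 mM (held) | 200 mM (held) | 200 mM (held) |
| remark | run made earlier | run made earlier | run made earlier |  |  |
| time |  |  |  | 50 min | 12 min |

- north-west (time / min: target / %): 2.00: 0.6; 4.00: 0.9; 8.00: 4.8; 12.0: 10.9; 25.0: 24.3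
- south-east (time / min: target / %): 2.00: 0; 4.00: 0.8; 8.00: 2.2; 12.0: 5.4; 25.0: 15.3
- south-west (time / min: target / %): 2.00: 0.3; 4.00: 0.1; 8.00: 1.5; 12.0: 3.7; 25.0: 9.5

(scatter of a reading: 0.3 percentage points)

- as a solid, counted per litre of solution: solid substrate
- at the start none of the gas phase is in solution
- at the start none of the solid substrate is in solution
- what has only dissolved of solid substrate counts as not reacted

- the flask that ends with the higher amount of target, in percent of the solid substrate charged, or "neither" when 2 percentage points or less lies between them (Sunday's / Monday's / neither)
- final target, as a percentage of the solid substrate charged, in Sunday's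
- final target, as a percentage of the solid substrate charged, in Monday's

The plateau rate, the molar target gained per minute while a flask stays on this shared line, is read from the last south-west readings:

v = (0.171 M − 0.0666 M) / (25.0 min − 12.0 min) = 0.00803 M min⁻¹

Monday's is the north-west flask stopped at 12 min, so it stands near 10.9%. I turn the question round: for Sunday's not to win by more than 2 percentage points, its target must stay at or below

c(target) = (10.9% + 2 points) × 2.0 M = 0.258 M

The line passes this at 35.8 min, so Sunday's would have to leave the line before then. The south-east run has not fallen below it at 25.0 min, with 0.184 M, more than the 0.171 M of the south-west run. If time on the line scales with the charge, Sunday's stays on until at least 41.7 min, later than that. Past that time the line is only my estimate, but I run it to the end: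

c(target) = 0.171 M + v × (50 min − 25.0 min) = 0.372 M, or 18.6%

The forecast, holding that “the rate is zero order in solid charged”, names Sunday's with 19.5% against 11%, a little higher than my Sunday's figure.

The flask gives Sunday's, with 19.0% against 10.5%.

    gas phase ⇌ dissolved gas, rate k1*(csat - [dissolved gas]) (kL = 0.0980 min⁻¹)
    starting material + dissolved gas → target (k = 0.430 L mol⁻¹ min⁻¹)
    solid substrate ⇌ starting material, rate k3*(cs3 - [starting material]) while solid is left; crystals form when [starting material] > cs3 (solubility = 0.640 M, k = 0.0850 min⁻¹)
    starting material → side product (k = 0.0800 min⁻¹)
    target ⇌ isomer of the product (K = 0.450, k = 0.0150 min⁻¹)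

In Sunday's, starting material is made 1.01 times as fast as it is used up at 23.4 min and 1.00 times at 50.0 min, and it stands at 13.2% at 25.0 min and 13.3% at 50.0 min, beside dissolved gas at 0.0930 M at 25.0 min and 0.0924 M at 50.0 min. At 50.0 min its passing into side product runs 2.0 times as fast as its use for target. In the neighbour flask with 1.2 M of solid substrate, read at 50 min, the plateau rate gives 0.372 M, or 31.0%. That flask holds 25.4%, less than the line, with solid substrate at 0% and starting material at 2.98%.

Readings and results are calculated for an exercise; scatter was added.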